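The question is how much of the charged free catalyst still works when 10 % of the substrate has gone.

| setting | noon | summer | flask |
|---|---|---|---|
| substrate | 1 M | 2.2 M | 1.5 M |
| free catalyst | 13 mM | 13 mM | 13 mM |
| remark | run made earlier | run made earlier |  |

| run | time / h | product / % |
|---|---|---|
| noon | 0.417 | 6.8 |
| noon | 0.833 | 12.2 |
| noon | 1.33 | 16.7 |
| noon | 1.50 | 17.9 |
| noon | 2.00 | 20.5 |
| noon | 2.50 | 22.2 |
| noon | 3.00 | 24.3 |
| summer | 0.167 | 3.4 |
| summer | 0.500 | 7.2 |
| summer | 0.833 | 11.0 |
| summer | 1.33 | 15.0 |
| summer | 2.00 | 19.1 |
| summer | 2.50 | 21.5 |
| summer | 3.00 | 22.9 |

(readings scatter by 0.5 percentage points)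

1. factor on the rate of making product when 10 % of the substrate are converted if free catalyst is charged twice over
2. factor on the rate when 10 % of the substrate are converted if free catalyst is charged at 120 mM instead

The summer charge holds twice the noon substrate, yet the percent curves nearly coincide: at 3.00 h the depth ln(charged/left) reads 0.278 at noon and 0.260 in summer. So follow one free catalyst: at each fork it turns over or dies, and at the same catalyst charge more substrate brings more turns per hour while each turn takes a smaller fraction of the substrate. That gives the catalyst's reach, the final depth of a charge.

The noon readings give depths 0.197 at 1.50 h and 0.278 at 3.00 h. If each equal interval adds a fixed fraction of the one before, the reach is the square of the first depth over twice the first depth less the second, a reading of 0.335 that carries the scatter of both points.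

The mark of 10 % needs depth 0.105, so my reckoning leaves 68.6 % of the catalyst alive. Taking the reach to grow in step with the charge, which no earlier run tests, my reckoning gives factors of 2.46 for the doubled charge and 13.0 for 120 mM.

The forecast is lower, at 2.35 and 12: “Charge dependence is extrapolated, so I shade both downward”.

The flask gives 2.38 and 12.5.

    substrate + free catalyst → catalyst intermediate (k = 20.0 L mol⁻¹ h⁻¹)
    catalyst intermediate → free catalyst + product (k = 81.0 h⁻¹)
    2 free catalyst → spent catalyst A (k = 15.0 L mol⁻¹ h⁻¹)
    free catalyst → spent catalyst B (k = 0.630 h⁻¹)

The reach puts this flask's end at 28.5 % product, and the flask stands at 28.7 % after 30.0 h. Without the step to spent catalyst B, the rate in this flask at the mark is 1.37 times the actual one, the larger effect. The step to spent catalyst A is a part of the loss: without it the rate in this flask at the mark is 1.15 times the actual one.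

(The earlier runs and the new flask come from a simulation for an exercise, noise included.)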